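**Retrosynthetic overview**
1. Target 19 ⇐ 18 by semi-hydrogenation (the C5 propargyl group is an OsO4-inert masked allyl) ⇐ diol 16 by stannylene-directed methylation of O3.
2. 16 ⇐ bicyclo[3.2.1]oct-2-en-8-one 15 by exo-face syn-dihydroxylation, which sets C2 and C3.
3. Key step: 15 ⇐ 14 by gold-catalysed 6-endo-dig closure of an α-methoxy silyl enol ether onto one of two diastereotopic propargyl arms; this forms the six-membered ring last and sets both bridgeheads. The biomimetic quinone-ketal cation/propenylarene [5+2] cycloaddition is deliberately not used.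
4. 14 ⇐ enone 6 by trans-selective aryl 1,4-addition, Rubottom oxidation, O-methylation and enol silylation.
5. 6 ⇐ (S)-4-methylcyclopent-2-enone 3 by two successive α′-propargylations (through 5) ⇐ silyloxy enone 1, the only source of chirality (five-membered ring bought, bridging ring built second).

Assumptions: 1, 4 and 7 are taken as commercial. "Exo" means on the side of the C8 carbonyl bridge. 5 is drawn as the expected 4,5-trans epimer, whose C5 configuration is erased in step 3. 10–13 are drawn as the expected 2,3-trans epimer, whose C2 configuration is erased in step 8. Descriptor changes at C1/C5 between 15 and 16 are priority effects only, not inversions.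

Step 1
Reactants: 1 (S)-4-(tert-butyldimethylsilyloxy)cyclopent-2-en-1-one
Product: 3 (S)-4-methylcyclopent-2-en-1-one, via silyloxy ketone 2 (not isolated)
Conditions: Me2CuLi (1.2 equiv, from MeLi and CuI), Et2O, −78 °C; aq NH4Cl; crude 2, DBU, CH2Cl2, 0 °C to rt
Reagents that add atoms: lithium dimethylcuprate, [Li+].C[Cu-]C (prepared from methyllithium, C[Li])
Why: Gilman cuprate 1,4-addition occurs anti to the silyloxy group and so fixes the methyl-bearing centre, and DBU-promoted E1cB loss of silanolate then gives the transposed enone in which that centre (now C4, S) is untouched.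

Step 2
Reactants: 3 (S)-4-methylcyclopent-2-en-1-one; 4 3-bromo-1-(trimethylsilyl)prop-1-yne
Product: 5 (4R,5S)-4-methyl-5-[3-(trimethylsilyl)prop-2-yn-1-yl]cyclopent-2-en-1-one
Conditions: 3 added slowly to LiN(iPr)2 (1.05 equiv), THF, −78 °C; 4 (1.1 equiv), DMPU, −78 to −40 °C; aq NH4Cl
Reagents that add atoms: none
Why: Kinetic deprotonation of a cyclopent-2-enone takes place at the α′-carbon C5, and SN2 enolate alkylation with the reactive propargylic bromide occurs anti to the C4 methyl group, whose centre is not involved.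

Step 3
Reactants: 5 (4R,5S)-4-methyl-5-[3-(trimethylsilyl)prop-2-yn-1-yl]cyclopent-2-en-1-one; 4 3-bromo-1-(trimethylsilyl)prop-1-yne
Product: 6 (R)-4-methyl-5,5-bis[3-(trimethylsilyl)prop-2-yn-1-yl]cyclopent-2-en-1-one
Conditions: LiN(iPr)2 (1.1 equiv), THF, −78 °C; 4 (1.3 equiv), DMPU, −78 to −20 °C; aq NH4Cl
Reagents that add atoms: none
Why: A second kinetic α′-deprotonation and SN2 enolate alkylation builds the quaternary carbon, which carries two identical arms and is therefore not yet stereogenic, while the C4 centre is not involved.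

Step 4
Reactants: 6 (R)-4-methyl-5,5-bis[3-(trimethylsilyl)prop-2-yn-1-yl]cyclopent-2-en-1-one; 7 5-bromo-1,2,3-trimethoxybenzene
Product: 9 trimethyl{[(3R,4R)-4-methyl-3-(3,4,5-trimethoxyphenyl)-5,5-bis[3-(trimethylsilyl)prop-2-yn-1-yl]cyclopent-1-en-1-yl]oxy}silane, via arylmagnesium bromide 8 (not isolated)
Conditions: 7, Mg, THF, 40 °C; then 6, CuBr·SMe2 (10 mol%), Me3SiCl (2 equiv), THF, −78 to −40 °C; Et3N, cold aq NaHCO3 work-up, used crude
Reagents that add atoms: chlorotrimethylsilane, C[Si](C)(C)Cl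
Why: Copper-catalysed conjugate addition of the aryl Grignard reagent delivers the aryl group to C3 anti to the neighbouring C4 methyl group, setting the trans relationship of the future C7 and C6, and the enolate is trapped regiospecifically as the silyl enol ether.

Step 5
Reactants: 9 trimethyl{[(3R,4R)-4-methyl-3-(3,4,5-trimethoxyphenyl)-5,5-bis[3-(trimethylsilyl)prop-2-yn-1-yl]cyclopent-1-en-1-yl]oxy}silane
Product: 11 (2S,3S,4R)-2-hydroxy-4-methyl-3-(3,4,5-trimethoxyphenyl)-5,5-bis[3-(trimethylsilyl)prop-2-yn-1-yl]cyclopentan-1-one, via silyloxy ketone 10 (not isolated)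
Conditions: mCPBA (1.1 equiv), NaHCO3, CH2Cl2, −20 to 0 °C; then 1 M HCl, THF, 0 °C
Reagents that add atoms: 3-chloroperoxybenzoic acid, OOC(=O)c1cccc(Cl)c1
Why: Rubottom oxidation (epoxidation of the enol ether anti to the aryl group, 1,4-silyl shift, acid hydrolysis) places oxygen on the only enolisable carbon, and the configuration of this carbinol centre does not matter because it is erased in step 8.

Step 6
Reactants: 11 (2S,3S,4R)-2-hydroxy-4-methyl-3-(3,4,5-trimethoxyphenyl)-5,5-bis[3-(trimethylsilyl)prop-2-yn-1-yl]cyclopentan-1-one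
Product: 12 (2S,3S,4R)-2-methoxy-4-methyl-3-(3,4,5-trimethoxyphenyl)-5,5-bis[3-(trimethylsilyl)prop-2-yn-1-yl]cyclopentan-1-one
Conditions: Me3OBF4 (3 equiv), 1,8-bis(dimethylamino)naphthalene (3.5 equiv), CH2Cl2, 0 °C to rt
Reagents that add atoms: trimethyloxonium tetrafluoroborate, C[O+](C)C.F[B-](F)(F)F
Why: Meerwein-salt O-methylation with a hindered amine base is non-enolising, so the α-ketol is etherified without ketol transposition or C-alkylation and no stereocentre is touched.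

Step 7
Reactants: 12 (2S,3S,4R)-2-methoxy-4-methyl-3-(3,4,5-trimethoxyphenyl)-5,5-bis[3-(trimethylsilyl)prop-2-yn-1-yl]cyclopentan-1-one
Product: 13 (2S,3S,4R)-2-methoxy-4-methyl-5,5-di(prop-2-yn-1-yl)-3-(3,4,5-trimethoxyphenyl)cyclopentan-1-one
Conditions: K2CO3 (0.3 equiv), MeOH, rt
Reagents that add atoms: none
Why: Methoxide-catalysed protodesilylation of the alkynylsilanes frees both terminal alkynes, and any epimerisation next to the ketone is of no consequence.

Step 8
Reactants: 13 (2S,3S,4R)-2-methoxy-4-methyl-5,5-di(prop-2-yn-1-yl)-3-(3,4,5-trimethoxyphenyl)cyclopentan-1-one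
Product: 14 tert-butyl{[(3S,4R)-2-methoxy-4-methyl-5,5-di(prop-2-yn-1-yl)-3-(3,4,5-trimethoxyphenyl)cyclopent-1-en-1-yl]oxy}dimethylsilane
Conditions: tBuMe2SiOTf (1.5 equiv), Et3N (3 equiv), CH2Cl2, 0 °C to rt; chromatography on Et3N-deactivated silica
Reagents that add atoms: tert-butyldimethylsilyl trifluoromethanesulfonate, CC(C)(C)[Si](C)(C)OS(=O)(=O)C(F)(F)F
Why: Soft enolisation with silyl triflate and amine can only go toward C2, the sole enolisable α-carbon, giving one tetrasubstituted α-methoxy silyl enol ether and deliberately erasing the C2 stereocentre.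

Step 9
Reactants: 14 tert-butyl{[(3S,4R)-2-methoxy-4-methyl-5,5-di(prop-2-yn-1-yl)-3-(3,4,5-trimethoxyphenyl)cyclopent-1-en-1-yl]oxy}dimethylsilane
Product: 15 (1R,5S,6R,7S)-1-methoxy-6-methyl-5-(prop-2-yn-1-yl)-7-(3,4,5-trimethoxyphenyl)bicyclo[3.2.1]oct-2-en-8-one
Conditions: [(tBuXPhos)Au(NCMe)]SbF6 (3 mol%; tBuXPhos = 2-di-tert-butylphosphino-2′,4′,6′-triisopropylbiphenyl), acetone, H2O (2 equiv), 0 °C to rt, 30 min; Et3N quench
Reagents that add atoms: none
Why: In this key step cationic monovalent gold activates an alkyne for 6-endo-dig attack by the silyl enol ether carbon (gold-catalysed Conia-ene-type carbocyclisation; 5-exo closure would give a strained bicyclo[2.2.1]heptan-7-one), and because that carbon is attacked anti to the adjacent aryl group only the propargyl arm cis to the methyl group can close, which sets both bridgeheads at once and leaves the aryl exo and the methyl endo.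

Step 10
Reactants: 15 (1R,5S,6R,7S)-1-methoxy-6-methyl-5-(prop-2-yn-1-yl)-7-(3,4,5-trimethoxyphenyl)bicyclo[3.2.1]oct-2-en-8-one
Product: 16 (1S,2S,3S,5R,6R,7S)-2,3-dihydroxy-1-methoxy-6-methyl-5-(prop-2-yn-1-yl)-7-(3,4,5-trimethoxyphenyl)bicyclo[3.2.1]octan-8-one
Conditions: OsO4 (3 mol%), NMO (1.5 equiv), acetone/H2O 8:1, rt; aq NaHSO3 work-up
Reagents that add atoms: osmium tetroxide, O=[Os](=O)(=O)=O (catalytic oxygen carrier); N-methylmorpholine N-oxide, C[N+]1([O-])CCOCC1; water, O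
Why: Upjohn syn-dihydroxylation reaches the C2=C3 alkene from the exo face because the endo face is shielded by the two-carbon bridge and its endo methyl group, giving the cis-diol with both hydroxyls exo (2S,3S), while OsO4 leaves the alkyne untouched.

Step 11
Reactants: 16 (1S,2S,3S,5R,6R,7S)-2,3-dihydroxy-1-methoxy-6-methyl-5-(prop-2-yn-1-yl)-7-(3,4,5-trimethoxyphenyl)bicyclo[3.2.1]octan-8-one
Product: 18 (1S,2S,3S,5R,6R,7S)-2-hydroxy-1,3-dimethoxy-6-methyl-5-(prop-2-yn-1-yl)-7-(3,4,5-trimethoxyphenyl)bicyclo[3.2.1]octan-8-one, via stannylene acetal 17 (not isolated)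
Conditions: Bu2SnO (1.1 equiv), toluene, reflux, Dean–Stark; then MeI (5 equiv), CsF (2 equiv), DMF, 40 °C; aq KF work-up
Reagents that add atoms: iodomethane, CI
Why: Stannylene-acetal-mediated mono-alkylation of a cis-diol goes to the equatorial, less hindered oxygen (O3; O2 is axial and flanked by the quaternary bridgehead), and the near-neutral conditions avoid retro-aldol cleavage of the β-hydroxy ketone, with no stereocentre changed.

Step 12
Reactants: 18 (1S,2S,3S,5R,6R,7S)-2-hydroxy-1,3-dimethoxy-6-methyl-5-(prop-2-yn-1-yl)-7-(3,4,5-trimethoxyphenyl)bicyclo[3.2.1]octan-8-one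
Product: 19 (1S,2S,3S,5R,6R,7S)-2-hydroxy-1,3-dimethoxy-6-methyl-5-(prop-2-en-1-yl)-7-(3,4,5-trimethoxyphenyl)bicyclo[3.2.1]octan-8-one
Conditions: H2 (1 atm), Pd/CaCO3 poisoned with Pb(OAc)2 (Lindlar catalyst), quinoline, EtOAc, rt, stopped at 1 equiv uptake
Reagents that add atoms: none
Why: Lindlar semi-hydrogenation stops at the alkene, turning the propargyl group into the allyl group without touching the ketone, the arene or any stereocentre.

**Compound list**
1 | (S)-4-(tert-butyldimethylsilyloxy)cyclopent-2-en-1-one | O=C1C=C[C@@H](O[Si](C)(C)C(C)(C)C)C1 | starting material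
2 | (3S,4S)-4-(tert-butyldimethylsilyloxy)-3-methylcyclopentan-1-one (3,4-trans) | O=C1C[C@H](C)[C@@H](O[Si](C)(C)C(C)(C)C)C1 | intermediate
3 | (S)-4-methylcyclopent-2-en-1-one | O=C1C=C[C@@H](C)C1 | intermediate
4 | 3-bromo-1-(trimethylsilyl)prop-1-yne | C[Si](C)(C)C#CCBr | starting material
5 | (4R,5S)-4-methyl-5-[3-(trimethylsilyl)prop-2-yn-1-yl]cyclopent-2-en-1-one (4,5-trans) | C[Si](C)(C)C#CC[C@@H]1C(=O)C=C[C@H]1C | intermediate
6 | (R)-4-methyl-5,5-bis[3-(trimethylsilyl)prop-2-yn-1-yl]cyclopent-2-en-1-one | C[Si](C)(C)C#CCC1(CC#C[Si](C)(C)C)C(=O)C=C[C@H]1C | intermediate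
7 | 5-bromo-1,2,3-trimethoxybenzene | COc1cc(Br)cc(OC)c1OC | starting material
8 | (3,4,5-trimethoxyphenyl)magnesium bromide | COc1cc([Mg]Br)cc(OC)c1OC | intermediate
9 | trimethyl{[(3R,4R)-4-methyl-3-(3,4,5-trimethoxyphenyl)-5,5-bis[3-(trimethylsilyl)prop-2-yn-1-yl]cyclopent-1-en-1-yl]oxy}silane (aryl and methyl trans) | C[Si](C)(C)C#CCC1(CC#C[Si](C)(C)C)C(O[Si](C)(C)C)=C[C@H](c2cc(OC)c(OC)c(OC)c2)[C@H]1C | intermediate
10 | (2S,3S,4R)-4-methyl-3-(3,4,5-trimethoxyphenyl)-2-(trimethylsilyloxy)-5,5-bis[3-(trimethylsilyl)prop-2-yn-1-yl]cyclopentan-1-one | C[Si](C)(C)C#CCC1(CC#C[Si](C)(C)C)C(=O)[C@@H](O[Si](C)(C)C)[C@H](c2cc(OC)c(OC)c(OC)c2)[C@H]1C | intermediate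
11 | (2S,3S,4R)-2-hydroxy-4-methyl-3-(3,4,5-trimethoxyphenyl)-5,5-bis[3-(trimethylsilyl)prop-2-yn-1-yl]cyclopentan-1-one | C[Si](C)(C)C#CCC1(CC#C[Si](C)(C)C)C(=O)[C@@H](O)[C@H](c2cc(OC)c(OC)c(OC)c2)[C@H]1C | intermediate
12 | (2S,3S,4R)-2-methoxy-4-methyl-3-(3,4,5-trimethoxyphenyl)-5,5-bis[3-(trimethylsilyl)prop-2-yn-1-yl]cyclopentan-1-one | C[Si](C)(C)C#CCC1(CC#C[Si](C)(C)C)C(=O)[C@@H](OC)[C@H](c2cc(OC)c(OC)c(OC)c2)[C@H]1C | intermediate
13 | (2S,3S,4R)-2-methoxy-4-methyl-5,5-di(prop-2-yn-1-yl)-3-(3,4,5-trimethoxyphenyl)cyclopentan-1-one | C#CCC1(CC#C)C(=O)[C@@H](OC)[C@H](c2cc(OC)c(OC)c(OC)c2)[C@H]1C | intermediate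
14 | tert-butyl{[(3S,4R)-2-methoxy-4-methyl-5,5-di(prop-2-yn-1-yl)-3-(3,4,5-trimethoxyphenyl)cyclopent-1-en-1-yl]oxy}dimethylsilane | C#CCC1(CC#C)C(O[Si](C)(C)C(C)(C)C)=C(OC)[C@H](c2cc(OC)c(OC)c(OC)c2)[C@H]1C | intermediate
15 | (1R,5S,6R,7S)-1-methoxy-6-methyl-5-(prop-2-yn-1-yl)-7-(3,4,5-trimethoxyphenyl)bicyclo[3.2.1]oct-2-en-8-one (aryl exo, methyl endo) | C#CC[C@]12CC=C[C@](OC)(C1=O)[C@H](c1cc(OC)c(OC)c(OC)c1)[C@H]2C | intermediate
16 | (1S,2S,3S,5R,6R,7S)-2,3-dihydroxy-1-methoxy-6-methyl-5-(prop-2-yn-1-yl)-7-(3,4,5-trimethoxyphenyl)bicyclo[3.2.1]octan-8-one (both hydroxyls exo) | C#CC[C@]12C[C@H](O)[C@H](O)[C@](OC)(C1=O)[C@H](c1cc(OC)c(OC)c(OC)c1)[C@H]2C | intermediate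
17 | 2,3-O-(dibutylstannylene) acetal of 16 (2,2-dibutyl-1,3,2-dioxastannolane across O2 and O3) | C#CC[C@]12C[C@@H]3O[Sn](CCCC)(CCCC)O[C@@H]3[C@](OC)(C1=O)[C@H](c1cc(OC)c(OC)c(OC)c1)[C@H]2C | intermediate
18 | (1S,2S,3S,5R,6R,7S)-2-hydroxy-1,3-dimethoxy-6-methyl-5-(prop-2-yn-1-yl)-7-(3,4,5-trimethoxyphenyl)bicyclo[3.2.1]octan-8-one | C#CC[C@]12C[C@H](OC)[C@H](O)[C@](OC)(C1=O)[C@H](c1cc(OC)c(OC)c(OC)c1)[C@H]2C | intermediate
19 | (1S,2S,3S,5R,6R,7S)-2-hydroxy-1,3-dimethoxy-6-methyl-5-(prop-2-en-1-yl)-7-(3,4,5-trimethoxyphenyl)bicyclo[3.2.1]octan-8-one | C=CC[C@]12C[C@H](OC)[C@H](O)[C@](OC)(C1=O)[C@H](c1cc(OC)c(OC)c(OC)c1)[C@H]2C | target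

**Totals**
Total step count: 12. Longest linear sequence: 12 steps (1 to 19; 4 and 7 are bought and used directly).

**Three steps most likely to fail**

Step 9 (gold cyclisation). The risks are 5-exo closure, gold-mediated hydration of the second alkyne, or simple hydrolysis of the enol ether back to 13. The fallback makes the same C1–C2 bond by zerovalent-palladium-catalysed intramolecular ketone α-alkenylation and sets out from diyne ketone 13. NBS with catalytic AgNO3 in acetone gives (2S,3S,4R)-5,5-bis(3-bromoprop-2-yn-1-yl)-2-methoxy-4-methyl-3-(3,4,5-trimethoxyphenyl)cyclopentan-1-one F1. Diimide, generated from 2-nitrobenzenesulfonylhydrazide and Et3N in THF/iPrOH, reduces both bromoalkynes to give (2S,3S,4R)-5,5-bis[(Z)-3-bromoprop-2-en-1-yl]-2-methoxy-4-methyl-3-(3,4,5-trimethoxyphenyl)cyclopentan-1-one F2. Pd(PPh3)4 (10 mol%) and KOPh in THF at 60 °C couple the potassium enolate with the vinyl bromide on the face anti to the aryl group, where geometry allows only six-membered ring closure, to give (1R,5S,6R,7S)-5-[(Z)-3-bromoprop-2-en-1-yl]-1-methoxy-6-methyl-7-(3,4,5-trimethoxyphenyl)bicyclo[3.2.1]oct-2-en-8-one F3. KOtBu in THF at −20 °C then anti-eliminates HBr from the remaining (Z)-bromoalkene and returns the terminal alkyne, so the fallback comes back to the route at compound 15.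

Step 2 (first α′-alkylation of enone 3). The risks are self-condensation of the volatile cyclopentenone enolate, over-alkylation and loss of ee through γ-deprotonation. The fallback sets out from compound 1 and installs the first arm by three-component coupling instead of enone deprotonation. Conjugate addition of Me3ZnLi (from Me2Zn and MeLi, THF, −78 °C) is followed by alkylation of the resulting enolate with 4 in the presence of HMPA to give all-trans (2S,3S,4S)-4-(tert-butyldimethylsilyloxy)-3-methyl-2-[3-(trimethylsilyl)prop-2-yn-1-yl]cyclopentan-1-one F4. DBU in CH2Cl2 then eliminates the silanol, so the fallback comes back to the route at compound 5, and step 3 follows unchanged on this non-volatile enone.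

Step 11 (selective O3 methylation). The risks are sluggish or unselective alkylation of the stannylene and retro-aldol cleavage. The fallback differentiates the two hydroxyls by orthoester opening instead of direct selective alkylation and sets out from diol 16. MeC(OMe)3 with catalytic camphorsulfonic acid in CH2Cl2 gives the cyclic 2,3-orthoacetate of 16 F5, a 2-methoxy-2-methyl-1,3-dioxolane fused across O2 and O3 as a mixture of epimers at the orthoester carbon. Hydrolysis in 80% aqueous AcOH opens it to the axial ester, (1S,2S,3S,5R,6R,7S)-3-hydroxy-1-methoxy-6-methyl-8-oxo-5-(prop-2-yn-1-yl)-7-(3,4,5-trimethoxyphenyl)bicyclo[3.2.1]octan-2-yl acetate F6. Me3OBF4 with 1,8-bis(dimethylamino)naphthalene methylates the free equatorial 3-hydroxyl to give (1S,2S,3S,5R,6R,7S)-1,3-dimethoxy-6-methyl-8-oxo-5-(prop-2-yn-1-yl)-7-(3,4,5-trimethoxyphenyl)bicyclo[3.2.1]octan-2-yl acetate F7. K2CO3 in MeOH at 0 °C removes the acetate, so the fallback comes back to the route at compound 18.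

**Further compounds**
F1 | step 9 | (2S,3S,4R)-5,5-bis(3-bromoprop-2-yn-1-yl)-2-methoxy-4-methyl-3-(3,4,5-trimethoxyphenyl)cyclopentan-1-one | BrC#CCC1(CC#CBr)C(=O)[C@@H](OC)[C@H](c2cc(OC)c(OC)c(OC)c2)[C@H]1C
F2 | step 9 | (2S,3S,4R)-5,5-bis[(Z)-3-bromoprop-2-en-1-yl]-2-methoxy-4-methyl-3-(3,4,5-trimethoxyphenyl)cyclopentan-1-one | Br/C=C\CC1(C/C=C\Br)C(=O)[C@@H](OC)[C@H](c2cc(OC)c(OC)c(OC)c2)[C@H]1C
F3 | step 9 | (1R,5S,6R,7S)-5-[(Z)-3-bromoprop-2-en-1-yl]-1-methoxy-6-methyl-7-(3,4,5-trimethoxyphenyl)bicyclo[3.2.1]oct-2-en-8-one | Br/C=C\C[C@]12CC=C[C@](OC)(C1=O)[C@H](c1cc(OC)c(OC)c(OC)c1)[C@H]2C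
F4 | step 2 | (2S,3S,4S)-4-(tert-butyldimethylsilyloxy)-3-methyl-2-[3-(trimethylsilyl)prop-2-yn-1-yl]cyclopentan-1-one | C[Si](C)(C)C#CC[C@@H]1C(=O)C[C@H](O[Si](C)(C)C(C)(C)C)[C@H]1C
F5 | step 11 | cyclic 2,3-orthoacetate of 16 (2-methoxy-2-methyl-1,3-dioxolane across O2 and O3) | C#CC[C@]12C[C@@H]3OC(C)(OC)O[C@@H]3[C@](OC)(C1=O)[C@H](c1cc(OC)c(OC)c(OC)c1)[C@H]2C
F6 | step 11 | (1S,2S,3S,5R,6R,7S)-3-hydroxy-1-methoxy-6-methyl-8-oxo-5-(prop-2-yn-1-yl)-7-(3,4,5-trimethoxyphenyl)bicyclo[3.2.1]octan-2-yl acetate | C#CC[C@]12C[C@H](O)[C@H](OC(C)=O)[C@](OC)(C1=O)[C@H](c1cc(OC)c(OC)c(OC)c1)[C@H]2C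
F7 | step 11 | (1S,2S,3S,5R,6R,7S)-1,3-dimethoxy-6-methyl-8-oxo-5-(prop-2-yn-1-yl)-7-(3,4,5-trimethoxyphenyl)bicyclo[3.2.1]octan-2-yl acetate | C#CC[C@]12C[C@H](OC)[C@H](OC(C)=O)[C@](OC)(C1=O)[C@H](c1cc(OC)c(OC)c(OC)c1)[C@H]2C
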